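**Retrosynthetic overview**
- Target 20 is 3,4,6-tribromo-2-(2,4-dibromophenoxy)phenol. The bromines ortho and para to the hydroxyl (C6, C4 of ring A) come last by bromination of phenol 19, which comes from methyl ether 17.
- The two bromines ortho to the ether oxygen (C3 of ring A, C2' of ring B) are traced back to trimethylsilyl groups in 16 (ipso-bromodesilylation).
- The strategy rests on ring B, C1'(O)–C2'(Br)–C3'(H)–C4'(Br)–C5'(H)–C6'(H), a 1-oxy-2,4-disubstituted benzene. It is cut into C1'–C2' (aryl silyl ynol ether 12) and C3'–C6' carrying the C4' bromine (5-bromo-2-pyrone 14). A [4+2] addition with loss of CO2 forms C2'–C3' and C1'–C6', so the crowded aryl–O–aryl bond is never made by arylation.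
- 12 comes from 2-bromo-6-methoxyphenol 1 by O-silylation, Br–Li exchange with 1,3 O→C silyl shift, vinylation with trichloroethylene, then elimination and C-silylation. 14 comes from coumalic acid by bromodecarboxylation.
- Ring order: ring A is bought; ring B is the only ring formed (step 6).

Key step: step 6

Remark: the target has no stereocentre. Ring A is numbered as the phenol (C1 OH, C2 OAr) and ring B with primed numbers. The E geometry of 9 is the expected one and is destroyed in step 4.

**Step 1**
Reactants: 1 2-bromo-6-methoxyphenol; 2 chlorotrimethylsilane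
Product: 3 (2-bromo-6-methoxyphenoxy)trimethylsilane
Conditions: Me3SiCl (1.1 equiv), Et3N, CH2Cl2, 0 °C to rt; filter under argon, concentrate
Reagents that add atoms: chlorotrimethylsilane (compound 2), C[Si](C)(C)Cl
Why: Standard O-silylation of a phenol (silyl ether formation) with Et3N taking up HCl, which sets up the silyl transfer of step 2.

**Step 2**
Reactants: 3 (2-bromo-6-methoxyphenoxy)trimethylsilane
Product: 6 2-methoxy-6-(trimethylsilyl)phenol, via aryllithium 4 (not isolated), via lithium phenolate 5 (not isolated)
Conditions: n-BuLi (1.1 equiv), THF, −78 °C to rt; then aq NH4Cl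
Reagents that add atoms: none
Why: Bromine–lithium exchange is followed by the anionic 1,3 O→C silyl shift (retro-Brook rearrangement), driven by formation of the lithium phenolate, which should place Me3Si on the carbon that carried bromine.

**Step 3**
Reactants: 6 2-methoxy-6-(trimethylsilyl)phenol; 7 trichloroethylene
Product: 9 (E)-[2-(1,2-dichloroethenyloxy)-3-methoxyphenyl]trimethylsilane, via dichloroacetylene 8 (not isolated)
Conditions: K2CO3, DMF, 70 °C
Reagents that add atoms: trichloroethylene (compound 7), ClC=C(Cl)Cl
Why: Known vinylation of phenols with trichloroethylene: base-induced loss of HCl gives dichloroacetylene, the phenolate adds anti and protonation should give the E-1,2-dichlorovinyl ether.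

**Step 4**
Reactants: 9 (E)-[2-(1,2-dichloroethenyloxy)-3-methoxyphenyl]trimethylsilane; 2 chlorotrimethylsilane
Product: 12 [2-methoxy-6-(trimethylsilyl)phenoxy]ethynyl(trimethyl)silane, via chloroalkynyl ether 10 (not isolated), via lithium acetylide 11 (not isolated)
Conditions: n-BuLi (2.2 equiv), THF, −78 to −40 °C; Me3SiCl, −78 °C to rt; aq NaHCO3 work-up, Et3N-deactivated silica
Reagents that add atoms: chlorotrimethylsilane (compound 2), C[Si](C)(C)Cl
Why: Ynol ether synthesis from a 1,2-dichlorovinyl ether: vinylic deprotonation and loss of LiCl give the chloroalkyne, chlorine–lithium exchange gives the acetylide and Me3SiCl caps it, with no aryl halide left to compete for butyllithium.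

**Step 5**
Reactants: 13 coumalic acid
Product: 14 5-bromo-2H-pyran-2-one
Conditions: NBS (1.1 equiv), LiOAc (cat.), MeCN–H2O, rt
Reagents that add atoms: N-bromosuccinimide, O=C1CCC(=O)N1Br
Why: Hunsdiecker-type bromodecarboxylation: C5 is the nucleophilic β-carbon of the O1–C6=C5 enol ester unit, so Br+ should add ipso to the carboxylate and loss of CO2 restores the pyrone.

**Step 6**
Reactants: 12 [2-methoxy-6-(trimethylsilyl)phenoxy]ethynyl(trimethyl)silane; 14 5-bromo-2H-pyran-2-one
Product: 16 [2-(4-bromo-2-(trimethylsilyl)phenoxy)-3-methoxyphenyl]trimethylsilane, via bridged lactone 15 (not isolated)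
Conditions: 14 (1.5 equiv), PhMe (degassed), 140 °C, sealed tube
Reagents that add atoms: none
Why: The electron-rich alkyne of 12 and the electron-poor diene C3=C4–C5=C6 of pyrone 14 should combine in a thermal, asynchronous inverse-electron-demand Diels–Alder reaction to the 2-oxabicyclo[2.2.2]octa-5,7-dien-3-one 15, which loses CO2 by retro-[4+2] and aromatises at once. The closest known reaction type is the benzannulation of 2-pyrones (coumalates, bromo-2-pyrones) with alkynes, including silyl- and heteroatom-substituted ones. Ring B is closed by an intermolecular [4+2] cycloaddition that forms C2'–C3' and C1'–C6' in one operation, with C1'/C2' from the ynol ether and C3'–C6' from pyrone C6–C3, followed by cycloreversion. No stereocentre survives, because the two bridgehead carbons of racemic 15 become sp2 when CO2 leaves. The step needs regioselectivity, which the substrate secures from both sides: the silyl-bearing carbon of the ynol ether is its nucleophilic terminus (charge building up on the oxygen-bearing carbon is stabilised by the oxygen lone pair and the β-silicon) and C6 is the most electrophilic diene terminus of the pyrone, so C2' bonds to pyrone C6 and C1' to pyrone C3, which puts the pyrone bromine para to the ether oxygen (C4'). The silyl group on C2' should survive the neutral thermal conditions and marks that carbon for bromine.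

**Step 7**
Reactants: 16 [2-(4-bromo-2-(trimethylsilyl)phenoxy)-3-methoxyphenyl]trimethylsilane
Product: 17 1-bromo-2-(2,4-dibromophenoxy)-3-methoxybenzene
Conditions: Br2 (2.1 equiv), CH2Cl2, −20 to 0 °C, dark; aq Na2S2O3
Reagents that add atoms: bromine, BrBr
Why: Ipso-bromodesilylation (electrophilic aromatic substitution at the silylated carbon): each Me3Si is ortho to an ether oxygen and the β-silyl arenium ion loses Me3SiBr faster than a C–H site loses a proton, while the only C–H site of similar reactivity (para to OMe on ring A) carries bromine in the target anyway.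

**Step 8**
Reactants: 17 1-bromo-2-(2,4-dibromophenoxy)-3-methoxybenzene
Product: 19 3-bromo-2-(2,4-dibromophenoxy)phenol, via aryloxydibromoborane 18 (not isolated)
Conditions: BBr3 (1.5 equiv), CH2Cl2, −78 to 0 °C; then H2O
Reagents that add atoms: none
Why: Lewis acid demethylation of an aryl methyl ether (O–B complex, bromide attack on methyl), which should leave the diaryl ether and the aryl bromides untouched; hydrolysis of the aryloxyborane frees the phenol.

**Step 9**
Reactants: 19 3-bromo-2-(2,4-dibromophenoxy)phenol
Product: 20 3,4,6-tribromo-2-(2,4-dibromophenoxy)phenol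
Conditions: Br2 (2.05 equiv), AcOH, rt
Reagents that add atoms: bromine, BrBr
Why: Electrophilic aromatic bromination directed by the free hydroxyl to its open ortho (C6) and para (C4) positions; C5 (meta to OH) and the bromine-deactivated ring B should react far more slowly, so two equivalents stop at the pentabromide.

**Compound list**
1 | 2-bromo-6-methoxyphenol | COc1cccc(Br)c1O | starting material
2 | chlorotrimethylsilane | C[Si](C)(C)Cl | starting material
3 | (2-bromo-6-methoxyphenoxy)trimethylsilane | COc1cccc(Br)c1O[Si](C)(C)C | intermediate
4 | (2-lithio-6-methoxyphenoxy)trimethylsilane | COc1cccc([Li])c1O[Si](C)(C)C | intermediate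
5 | lithium 2-methoxy-6-(trimethylsilyl)phenolate | COc1cccc([Si](C)(C)C)c1[O-].[Li+] | intermediate
6 | 2-methoxy-6-(trimethylsilyl)phenol | COc1cccc([Si](C)(C)C)c1O | intermediate
7 | trichloroethylene | ClC=C(Cl)Cl | starting material
8 | dichloroacetylene | ClC#CCl | intermediate
9 | (E)-[2-(1,2-dichloroethenyloxy)-3-methoxyphenyl]trimethylsilane | COc1cccc([Si](C)(C)C)c1O/C(Cl)=C\Cl | intermediate
10 | [2-(chloroethynyloxy)-3-methoxyphenyl]trimethylsilane | COc1cccc([Si](C)(C)C)c1OC#CCl | intermediate
11 | lithium [2-methoxy-6-(trimethylsilyl)phenoxy]acetylide | COc1cccc([Si](C)(C)C)c1OC#C[Li] | intermediate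
12 | [2-methoxy-6-(trimethylsilyl)phenoxy]ethynyl(trimethyl)silane | COc1cccc([Si](C)(C)C)c1OC#C[Si](C)(C)C | intermediate
13 | coumalic acid (2-oxo-2H-pyran-5-carboxylic acid) | O=C(O)c1ccc(=O)oc1 | starting material
14 | 5-bromo-2H-pyran-2-one | O=c1ccc(Br)co1 | intermediate
15 | 7-bromo-5-[2-methoxy-6-(trimethylsilyl)phenoxy]-6-(trimethylsilyl)-2-oxabicyclo[2.2.2]octa-5,7-dien-3-one (racemic) | COc1cccc([Si](C)(C)C)c1OC1=C([Si](C)(C)C)C2OC(=O)C1C=C2Br | intermediate
16 | [2-(4-bromo-2-(trimethylsilyl)phenoxy)-3-methoxyphenyl]trimethylsilane | COc1cccc([Si](C)(C)C)c1Oc1ccc(Br)cc1[Si](C)(C)C | intermediate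
17 | 1-bromo-2-(2,4-dibromophenoxy)-3-methoxybenzene | COc1cccc(Br)c1Oc1ccc(Br)cc1Br | intermediate
18 | dibromo[3-bromo-2-(2,4-dibromophenoxy)phenoxy]borane | BrB(Br)Oc1cccc(Br)c1Oc1ccc(Br)cc1Br | intermediate
19 | 3-bromo-2-(2,4-dibromophenoxy)phenol | Oc1cccc(Br)c1Oc1ccc(Br)cc1Br | intermediate
20 | 3,4,6-tribromo-2-(2,4-dibromophenoxy)phenol | Oc1c(Br)cc(Br)c(Br)c1Oc1ccc(Br)cc1Br | target

**Total step count:** 9
**Longest linear sequence:** 8 steps (steps 1–4 and 6–9; step 5 is a one-step branch)

**Steps most likely to fail**

Step 6. The cycloaddition is slowed by the two bulky groups on the alkyne, so thermal oligomerisation, adventitious hydration or desilylation of the ynol ether may outrun it. The fallback gives up the cycloaddition and makes the ether bond by metal-free O-arylation. It sets out from phenol 6. The salt (2,4-dibromophenyl)(2,4,6-trimethoxyphenyl)iodonium tosylate F1 would be made from commercial 2,4-dibromo-1-iodobenzene with mCPBA, TsOH·H2O and 1,3,5-trimethoxybenzene. With K2CO3 in toluene at 50 °C it should transfer only the dibromophenyl group to the phenolate of 6, giving [2-(2,4-dibromophenoxy)-3-methoxyphenyl]trimethylsilane F2. Br2 (1.05 equiv, CH2Cl2, 0 °C) then replaces the single remaining silyl group, and the route is rejoined at 17.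

Step 4. Vinylic deprotonation and chloride loss next to the doubly flanked aryloxy group may be sluggish, leaving butyllithium to add to the chloroalkynyl ether or expel the phenolate; the ynol ether may also hydrate during isolation. The fallback builds the two-carbon unit by a Corey–Fuchs-type sequence in which fast bromine–lithium exchange replaces the deprotonation. It sets out from phenol 6. Formylation with acetic formic anhydride and pyridine should give 2-methoxy-6-(trimethylsilyl)phenyl formate F3. Dibromomethylenation with CBr4 and PPh3 in CH2Cl2 at 0 °C should give [2-(2,2-dibromoethenyloxy)-3-methoxyphenyl]trimethylsilane F4. n-BuLi (2.1 equiv, THF, −78 °C) should then deliver lithium acetylide 11, and Me3SiCl brings the route back at 12.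

Step 7. HBr released by competing C–H bromination para to the methoxy group may cause protodesilylation alongside bromodesilylation, and exchange at the bromine-deactivated ring B may be slow; either would lose a position marker. The fallback separates removal of silicon from introduction of bromine. It sets out from 16. ICl (2.2 equiv, CH2Cl2, −78 to 0 °C) should effect clean low-temperature iododesilylation to 1-iodo-2-(4-bromo-2-iodophenoxy)-3-methoxybenzene F5. Copper-mediated aromatic halogen exchange with CuBr (monovalent copper, excess, DMF, 140 °C) should then turn both aryl iodides into bromides, and the route is rejoined at 17.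

**Further compounds**
F1 | step 6 | (2,4-dibromophenyl)(2,4,6-trimethoxyphenyl)iodonium 4-methylbenzenesulfonate | COc1cc(OC)c([I+]c2ccc(Br)cc2Br)c(OC)c1.Cc1ccc(S(=O)(=O)[O-])cc1
F2 | step 6 | [2-(2,4-dibromophenoxy)-3-methoxyphenyl]trimethylsilane | COc1cccc([Si](C)(C)C)c1Oc1ccc(Br)cc1Br
F3 | step 4 | 2-methoxy-6-(trimethylsilyl)phenyl formate | COc1cccc([Si](C)(C)C)c1OC=O
F4 | step 4 | [2-(2,2-dibromoethenyloxy)-3-methoxyphenyl]trimethylsilane | COc1cccc([Si](C)(C)C)c1OC=C(Br)Br
F5 | step 7 | 1-iodo-2-(4-bromo-2-iodophenoxy)-3-methoxybenzene | COc1cccc(I)c1Oc1ccc(Br)cc1I
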